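## The problem

The target, (1S)-1-[5-(2,5-dihydroxyphenyl)furan-3-yl]-4-methylpent-3-en-1-yl 3-methylbut-2-enoate, is a 2,4-disubstituted furan. Furan C2 is bonded to a hydroquinone ring, and furan C4 carries a side chain whose first carbon is the only stereocentre. That carbon bears the ester oxygen and a CH2 leading to a 2-methylprop-1-enyl group, so the chain is a linear prenyl unit. Prenyl-metal additions to an aldehyde normally give the α,α-dimethylallyl isomer instead. No second stereo element exists to relay from, so the (S) configuration must come from a catalyst or reagent, and it must then survive as a furylic C–O bond that ionises easily. The free hydroquinone oxidises in air, the furan and the trisubstituted alkene dislike acid and electrophilic oxidants, the furylic ester can racemise or eliminate, and the unsaturated ester can deconjugate under base. The late steps must therefore be near neutral, and the phenol protection must come off without acid, strong base or hydrogen. The enabling feature is that the carbinol carbon sits between furan C4 and a CH2 bonded to an alkene sp2 carbon. With boron in place of oxygen, the carbinol carbon and that CH2 are a vinyl group that has taken up a furyl group at its α-carbon and an alkenyl group at its β-carbon. The remaining task is a furan with the aryl at C2, a handle at C4 and nothing at C3 or C5.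

## Retrosynthesis

**O–Si bonds.** Target 18 is traced to its bis(triisopropylsilyl) ether 17. Aryl silyl ethers fall to buffered fluoride, which spares the ester, the furan and the alkene. Acetal, benzyl and methyl ethers would need acid, hydrogen or a boron trihalide at the end. Triisopropylsilyl is chosen over smaller silyl groups because it must survive a sulfonic acid, an acetate base at 80 °C and a basic oxidation.

**Acyl C–O bond.** Ester 17 is cut at the acyl–oxygen bond to alcohol 15 and 3-methylbut-2-enoic acid 16. Acylation at oxygen leaves the stereocentre untouched. Displacement at the furylic carbon would invite ionisation. Carrying the ester earlier would expose it to organolithium and perborate.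

**C–O from C–B.** Alcohol 15 is traced to the secondary pinacol boronate 14. Oxidation of a C–B bond goes with retention, so the stereochemical problem moves to a configurationally stable boronate. Asymmetric reduction of the corresponding furyl ketone was set aside because its β,γ-double bond would slip into conjugation.

**Two C–C bonds (key cut).** Boronate 14 is cut at the furan C4–carbinol bond and at the CH2–alkenyl bond. This gives furyl pinacol boronate 8, vinyllithium 10 and 2-methylprop-1-enyl triflate 12, joined through ate complex 13. The linear prenyl chain arises directly, and boron marks the future C–O carbon. The precursor 8 is achiral and carries no side chain. The forward step needs catalyst control of one stereocentre and migration in preference to direct cross-coupling.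

**The two small partners.** Triflate 12 comes from isobutyraldehyde 11 by O-sulfonylation of its enol; the two β-methyl groups remove any geometry question. Vinyllithium 10 comes from tetravinylstannane 9 by tin–lithium exchange, which gives it free of halide.

**C–B from C–I.** Boronate 8 is traced to 4-iodofuran 7. Direct C–H borylation of a 2-arylfuran would go to C5, so a halogen at C4 is needed.

**Furan ring.** Iodofuran 7 is cut at the aroyl–alkyne bond, the C4–I bond and the ring O–C2 bond. This leads to acid chloride 4, propargyl tetrahydropyranyl ether 5 and iodide, through ynone 6. The aryl at C2 and the iodine at C4 follow from the connectivity, which selective coupling on a dihalofuran would have to achieve by discrimination.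

**Arene.** Acid chloride 4 comes from acid 3, and 3 from 2,5-dihydroxybenzoic acid 1 by exhaustive silylation (silyl ester 2) and selective cleavage of the silyl ester. The oxygenation pattern is bought.

## Roads not taken

Alternative 1: The furan is cut at its C3=C4 bond, at the dihydrofuran oxidation level. Bis-allylic ether A2 would close with the second-generation Grubbs catalyst to 2,5-dihydrofuran A1, followed by dehydrogenation and removal of the methoxymethyl groups.
- Merits: closure of a 2,5-dihydrofuran from a vinyl group and a 1,1-disubstituted alkene is dependable. The prenyl and ester alkenes are poor metathesis partners, so chemoselectivity is plausible. No tin and no ate complex are involved. The ring closure is probably more certain than the coupling chosen here.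
- Weak points: A1 is at the oxidation level of a furan plus a carboxylic acid. It can aromatise by 1,4-elimination of the allylic ester, which deletes the stereocentre. The dehydrogenating agent must spare an electron-rich arene and a prenyl group. Acidic acetal removal at the end threatens the furylic ester. The stereocentre in A2 still needs its own enantioselective step.
- Comparison: the chosen plan accepts a less tested key step. In return the furan is made early by condensation, no aromatisation occurs after the stereocentre exists, and deprotection is by fluoride.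

Alternative 2: The hydroquinone ring is cut into three pieces. The zerovalent chromium carbene A5 and ethynylfuran A4 would combine with one CO ligand in a Dötz benzannulation to give monomethyl ether A3.
- Merits: a terminal alkyne places its substituent next to the new phenol, so the substitution pattern is right. The step is convergent and has no stereochemical task.
- Weak points: the key step builds the one ring that is commercial with the correct oxygens. Stoichiometric chromium is needed, and the vinyl carbene A5 is labile. A4 must already contain the stereocentre and the furylic ester, and is no easier to make than 8. Reagents that cleave an aryl methyl ether do not spare the ester, furan and alkene. A detour through the quinone oxidation level would expose the furan to an oxidant.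
- Comparison: this road needs no chiral ligand. The chosen plan sets against it a bought arene, catalytic metal only, and silyl groups that leave under buffered fluoride.

Alternative 3: The ring O–C2 bond and the ester C–O bond are cut together. Ph3PAuCl with the silver salt of one enantiomer of 3,3'-bis(2,4,6-triisopropylphenyl)-1,1'-binaphthyl-2,2'-diyl phosphate would activate the alkyne of ynenal A7. The aldehyde oxygen would close the furan, and acid 16 would capture the resulting cation to give A6.
- Merits: ring, C–O bond, ester and stereocentre form in one step. On step count this road is clearly better than the chosen plan.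
- Weak points: enantioselection rests on a chiral ion pair steering a weak, achiral carboxylic acid onto a furyl-stabilised cation. The product is a furylic ester that the Lewis acid can re-ionise, so selectivity can erode. The prenyl alkene is homoallylic to the cation and can take part, and proton loss to a diene is open. The skipped dienal A7 is prone to conjugation.
- Comparison: the chosen plan is longer. Its stereocentre is set by a ligand on palladium in a known reaction type and is stored as a C–B bond, and the ester is introduced under non-ionising conditions.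

Key step: step 7

Assumption: the sense of induction for 3-furyl migration is taken to follow that of phenyl migration with this ligand family, recalled rather than verified, so the (Rp,Rp) ligand is specified for the (S)-boronate; the (Sp,Sp) antipode would be used if the sense proved opposite.

## Route

Step 1
Reactants: 1 2,5-dihydroxybenzoic acid
Product: 3 2,5-bis(triisopropylsilyloxy)benzoic acid, via silyl ester 2 (not isolated)
Conditions: TIPSOTf (3.3 equiv), Et3N, CH2Cl2, 0 °C to rt; then K2CO3, MeOH/THF/H2O, 0 °C; aq. citric acid work-up
Reagents that add atoms: triisopropylsilyl trifluoromethanesulfonate, CC(C)[Si](OS(=O)(=O)C(F)(F)F)(C(C)C)C(C)C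
Why: The silyl triflate silylates the hydrogen-bonded ortho phenol as well as the other phenol and the acid; the silyl ester is far more labile than the hindered aryl silyl ethers and is cleaved selectively by brief carbonate hydrolysis.

Step 2
Reactants: 3 2,5-bis(triisopropylsilyloxy)benzoic acid
Product: 4 2,5-bis(triisopropylsilyloxy)benzoyl chloride
Conditions: (COCl)2, DMF (cat.), CH2Cl2, 0 °C to rt; volatiles removed, used crude
Reagents that add atoms: oxalyl chloride, ClC(=O)C(=O)Cl
Why: Acid chloride formation through the chloroiminium salt runs at or below room temperature, where aryl triisopropylsilyl ethers tolerate the hydrogen chloride formed.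

Step 3
Reactants: 4 2,5-bis(triisopropylsilyloxy)benzoyl chloride; 5 2-(prop-2-yn-1-yloxy)oxane
Product: 7 2-[2,5-bis(triisopropylsilyloxy)phenyl]-4-iodofuran, via ynone 6 (not isolated)
Conditions: PdCl2(PPh3)2 (2 mol%), CuI (4 mol%), Et3N (1.05 equiv), THF, rt; then NaI, TsOH·H2O, MeOH, rt
Reagents that add atoms: sodium iodide, [Na+].[I-]
Why: Sonogashira acylation gives ynone 6; acid and iodide then effect conjugate hydroiodination, methanolysis of the acetal and cyclodehydration, a known one-pot three-component synthesis of 3-halofurans. The connectivity of 6 places the aryl at C2 and the iodine at C4.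

Step 4
Reactants: 7 2-[2,5-bis(triisopropylsilyloxy)phenyl]-4-iodofuran
Product: 8 2-{5-[2,5-bis(triisopropylsilyloxy)phenyl]furan-3-yl}-4,4,5,5-tetramethyl-1,3,2-dioxaborolane
Conditions: B2pin2, PdCl2(dppf)·CH2Cl2 (3 mol%; dppf = 1,1'-bis(diphenylphosphino)ferrocene), KOAc, 1,4-dioxane, 80 °C
Reagents that add atoms: bis(pinacolato)diboron, CC1(C)OB(OC1(C)C)B1OC(C)(C)C(C)(C)O1
Why: Miyaura borylation of a heteroaryl iodide; the weak acetate base leaves the aryl silyl ethers intact and limits Suzuki coupling of the product.

Step 5
Reactants: 9 tetravinylstannane
Product: 10 vinyllithium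
Conditions: n-BuLi (2 equiv, hexanes), pentane, rt; solid filtered under argon, washed with pentane, dissolved in Et2O and titrated
Reagents that add atoms: n-butyllithium, [Li]CCCC
Why: Tin–lithium exchange; vinyllithium precipitates from the hydrocarbon while the tin by-product stays in solution, which gives a halide-free reagent.

Step 6
Reactants: 11 isobutyraldehyde
Product: 12 2-methylprop-1-enyl trifluoromethanesulfonate
Conditions: Tf2O, 2,6-di-tert-butyl-4-methylpyridine, CH2Cl2, 0 °C to reflux; careful distillation
Reagents that add atoms: trifluoromethanesulfonic anhydride, FC(F)(F)S(=O)(=O)OS(=O)(=O)C(F)(F)F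
Why: O-sulfonylation of an enolisable aldehyde and proton loss to a hindered, non-nucleophilic base gives the enol triflate; two identical β-methyl groups mean a single alkene isomer.

Step 7
Reactants: 8 2-{5-[2,5-bis(triisopropylsilyloxy)phenyl]furan-3-yl}-4,4,5,5-tetramethyl-1,3,2-dioxaborolane; 10 vinyllithium; 12 2-methylprop-1-enyl trifluoromethanesulfonate
Product: 14 2-[(1S)-1-{5-[2,5-bis(triisopropylsilyloxy)phenyl]furan-3-yl}-4-methylpent-3-en-1-yl]-4,4,5,5-tetramethyl-1,3,2-dioxaborolane, via lithium boronate complex 13 (not isolated)
Conditions: 10 (1.0 equiv), Et2O, 0 °C to rt; solvent exchanged for THF; Pd(OAc)2 (2 mol%), (Rp,Rp)-1,1'-bis[bis(4-methoxy-3,5-dimethylphenyl)phosphino]-2,2'-bis[(S)-α-(dimethylamino)benzyl]ferrocene (2.4 mol%), 12 (1.2 equiv), THF, 60 °C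
Reagents that add atoms: none
Why: Vinyllithium 10 adds to boron of 8 to give four-coordinate boronate 13; zerovalent palladium, formed from Pd(OAc)2 and the bisphosphine, adds oxidatively to triflate 12, and because triflate does not bind, the cationic divalent alkenylpalladium binds the vinyl group of 13. The furyl group then shifts from boron to the α-carbon anti to palladium (a metal-induced 1,2-metallate rearrangement), making the furan C4–C bond and an alkylpalladium at the former vinyl CH2; reductive elimination makes the CH2–alkenyl bond and returns the zerovalent catalyst. The closest known reaction type is the palladium-catalysed enantioselective conjunctive cross-coupling of vinylboron ate complexes with aryl and alkenyl triflates, in which aryl groups migrate; the 3-furyl group only extends the migrating group. No ring is closed. The one new stereocentre is fixed in the migration step by the face of the vinyl group that the chiral ferrocenyl bisphosphine (a Mandyphos ligand) lets palladium bind, so it is under catalyst control. The step needs the metallate shift to outrun direct transfer of furyl or vinyl from boron to palladium and β-hydride elimination from the alkylpalladium; the wide bite angle of the ligand, the halide-free lithium counter-ion, the triflate leaving group and the non-migrating pinacol oxygens serve this. Boron sits at a furan β-position, where attack of palladium on the ring is less favoured than in an α-borylated furan, and the aryl silyl ethers are spectators.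

Step 8
Reactants: 14 2-[(1S)-1-{5-[2,5-bis(triisopropylsilyloxy)phenyl]furan-3-yl}-4-methylpent-3-en-1-yl]-4,4,5,5-tetramethyl-1,3,2-dioxaborolane
Product: 15 (1S)-1-{5-[2,5-bis(triisopropylsilyloxy)phenyl]furan-3-yl}-4-methylpent-3-en-1-ol
Conditions: NaBO3·4H2O, THF/H2O (1:1), rt
Reagents that add atoms: sodium perborate tetrahydrate, [Na+].[O-]OB=O.O.O.O.O
Why: Oxidation of the C–B bond; the peroxide adds to boron and carbon migrates to oxygen with retention, so (S) is preserved. Perborate is nucleophilic and mildly basic, which spares the alkene, the furan and the aryl silyl ethers.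

Step 9
Reactants: 15 (1S)-1-{5-[2,5-bis(triisopropylsilyloxy)phenyl]furan-3-yl}-4-methylpent-3-en-1-ol; 16 3-methylbut-2-enoic acid
Product: 17 (1S)-1-{5-[2,5-bis(triisopropylsilyloxy)phenyl]furan-3-yl}-4-methylpent-3-en-1-yl 3-methylbut-2-enoate
Conditions: DCC, DMAP (cat.), CH2Cl2, 0 °C to rt
Reagents that add atoms: none
Why: Steglich esterification acylates at oxygen under near-neutral conditions, so the furylic C–O bond is never broken and the configuration is kept; the free acid with a carbodiimide avoids the acid chloride and amine base that promote deconjugation.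

Step 10
Reactants: 17 (1S)-1-{5-[2,5-bis(triisopropylsilyloxy)phenyl]furan-3-yl}-4-methylpent-3-en-1-yl 3-methylbut-2-enoate
Product: 18 (1S)-1-[5-(2,5-dihydroxyphenyl)furan-3-yl]-4-methylpent-3-en-1-yl 3-methylbut-2-enoate
Conditions: TBAF (2.2 equiv), AcOH (2.5 equiv), THF, 0 °C, argon, degassed solvents
Reagents that add atoms: none
Why: Fluoride cleaves aryl silyl ethers readily; acetic acid keeps the phenols protonated, which protects the hydroquinone from air oxidation and the ester from phenoxide-mediated cleavage.

## Compound list

1 | 2,5-dihydroxybenzoic acid | O=C(O)c1cc(O)ccc1O | starting material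
2 | triisopropylsilyl 2,5-bis(triisopropylsilyloxy)benzoate | CC(C)[Si](OC(=O)c1cc(O[Si](C(C)C)(C(C)C)C(C)C)ccc1O[Si](C(C)C)(C(C)C)C(C)C)(C(C)C)C(C)C | intermediate
3 | 2,5-bis(triisopropylsilyloxy)benzoic acid | OC(=O)c1cc(O[Si](C(C)C)(C(C)C)C(C)C)ccc1O[Si](C(C)C)(C(C)C)C(C)C | intermediate
4 | 2,5-bis(triisopropylsilyloxy)benzoyl chloride | ClC(=O)c1cc(O[Si](C(C)C)(C(C)C)C(C)C)ccc1O[Si](C(C)C)(C(C)C)C(C)C | intermediate
5 | 2-(prop-2-yn-1-yloxy)oxane | C#CCOC1CCCCO1 | starting material
6 | 1-[2,5-bis(triisopropylsilyloxy)phenyl]-4-(oxan-2-yloxy)but-2-yn-1-one | O=C(C#CCOC1CCCCO1)c1cc(O[Si](C(C)C)(C(C)C)C(C)C)ccc1O[Si](C(C)C)(C(C)C)C(C)C | intermediate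
7 | 2-[2,5-bis(triisopropylsilyloxy)phenyl]-4-iodofuran | Ic1coc(-c2cc(O[Si](C(C)C)(C(C)C)C(C)C)ccc2O[Si](C(C)C)(C(C)C)C(C)C)c1 | intermediate
8 | 2-{5-[2,5-bis(triisopropylsilyloxy)phenyl]furan-3-yl}-4,4,5,5-tetramethyl-1,3,2-dioxaborolane | CC1(C)OB(OC1(C)C)c2coc(-c3cc(O[Si](C(C)C)(C(C)C)C(C)C)ccc3O[Si](C(C)C)(C(C)C)C(C)C)c2 | intermediate
9 | tetravinylstannane | C=C[Sn](C=C)(C=C)C=C | starting material
10 | vinyllithium | [Li]C=C | intermediate
11 | isobutyraldehyde | CC(C)C=O | starting material
12 | 2-methylprop-1-enyl trifluoromethanesulfonate | CC(C)=COS(=O)(=O)C(F)(F)F | intermediate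
13 | lithium {5-[2,5-bis(triisopropylsilyloxy)phenyl]furan-3-yl}(ethenyl)(pinacolato)borate | [Li+].C=C[B-]1(OC(C)(C)C(C)(C)O1)c1coc(-c2cc(O[Si](C(C)C)(C(C)C)C(C)C)ccc2O[Si](C(C)C)(C(C)C)C(C)C)c1 | intermediate
14 | 2-[(1S)-1-{5-[2,5-bis(triisopropylsilyloxy)phenyl]furan-3-yl}-4-methylpent-3-en-1-yl]-4,4,5,5-tetramethyl-1,3,2-dioxaborolane | CC(C)=CC[C@H](B1OC(C)(C)C(C)(C)O1)c2coc(-c3cc(O[Si](C(C)C)(C(C)C)C(C)C)ccc3O[Si](C(C)C)(C(C)C)C(C)C)c2 | intermediate
15 | (1S)-1-{5-[2,5-bis(triisopropylsilyloxy)phenyl]furan-3-yl}-4-methylpent-3-en-1-ol | CC(C)=CC[C@H](O)c2coc(-c3cc(O[Si](C(C)C)(C(C)C)C(C)C)ccc3O[Si](C(C)C)(C(C)C)C(C)C)c2 | intermediate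
16 | 3-methylbut-2-enoic acid | CC(C)=CC(=O)O | starting material
17 | (1S)-1-{5-[2,5-bis(triisopropylsilyloxy)phenyl]furan-3-yl}-4-methylpent-3-en-1-yl 3-methylbut-2-enoate | CC(C)=CC[C@H](OC(=O)C=C(C)C)c2coc(-c3cc(O[Si](C(C)C)(C(C)C)C(C)C)ccc3O[Si](C(C)C)(C(C)C)C(C)C)c2 | intermediate
18 | (1S)-1-[5-(2,5-dihydroxyphenyl)furan-3-yl]-4-methylpent-3-en-1-yl 3-methylbut-2-enoate | CC(C)=CC[C@H](OC(=O)C=C(C)C)c1coc(-c2cc(O)ccc2O)c1 | target

## Step count and risks

Total steps: 10. Longest linear sequence: 8 (steps 1, 2, 3, 4, 7, 8, 9, 10); steps 5 and 6 are one-step side branches.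

**Step 7 (key step).** The electron-rich furyl group may transfer directly from boron to palladium, which would be a plain Suzuki-type coupling with no stereocentre. Enantiofacial discrimination may also be lower for a heteroaryl migrating group than for phenyl, and palladium may attack the free furan C5 of the ate complex.
Fallback: setting out from 8, the same boronate is made by stoichiometric chiral carbenoid homologation. 4-Methylpent-3-en-1-ol is acylated with N,N-diisopropylcarbamoyl chloride (Et3N, toluene, reflux) to 4-methylpent-3-en-1-yl N,N-diisopropylcarbamate F1. Carbamate-directed deprotonation with s-BuLi and (+)-sparteine (Et2O, −78 °C) gives the (R)-configured α-lithio carbamate F2. Addition of 8 gives, with retention at carbon, the lithium boronate complex F3. On warming (MgBr2·OEt2 in MeOH if the shift is slow) the furyl group migrates from boron to carbon with inversion and expels the carbamate, rejoining the route at 14.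

**Step 3.** The sulfonic acid may remove the silyl ether ortho to the ketone, after which the freed phenol closes onto the ynone instead of the furan forming. The hindered, electron-rich acid chloride may also acylate the alkyne slowly, leaving time for alkyne homocoupling.
Fallback: setting out from 3, the acid is converted (N,O-dimethylhydroxylamine hydrochloride, EDC·HCl, iPr2NEt, CH2Cl2) to 2,5-bis(triisopropylsilyloxy)-N-methoxy-N-methylbenzamide F4. Alkyne 5 is deprotonated with n-BuLi (THF, −78 °C) to [3-(oxan-2-yloxy)prop-1-yn-1-yl]lithium F5, which adds to F4 to give ynone 6, now isolated. Hydroiodination with NaI in AcOH at rt gives 1-[2,5-bis(triisopropylsilyloxy)phenyl]-3-iodo-4-(oxan-2-yloxy)but-2-en-1-one F6. Pyridinium 4-methylbenzenesulfonate in MeOH at 40 °C then removes the acetal and closes the ring, rejoining the route at 7. No palladium, no acid chloride and no strong acid are involved.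

**Step 9.** The double bond of the activated acid may move out of conjugation when DMAP acts as a base. The hindered secondary alcohol may react slowly enough for the activated acid to rearrange to an N-acylurea.
Fallback: setting out from 15, esterification with 2-(diethoxyphosphoryl)acetic acid (DCC, DMAP cat., CH2Cl2), which has no γ-hydrogens, gives (1S)-1-{5-[2,5-bis(triisopropylsilyloxy)phenyl]furan-3-yl}-4-methylpent-3-en-1-yl 2-(diethoxyphosphoryl)acetate F7. Horner–Wadsworth–Emmons olefination with acetone (NaH, THF, 0 °C to rt) builds the 3-methylbut-2-enoate in place and rejoins the route at 17.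

**Step 4.** Reduction of the C–I bond and coupling of the new boronate with unreacted iodide may compete, since the iodofuran is electron-rich and the product is itself a coupling partner.
Fallback: setting out from 7, iodine–magnesium exchange with iPrMgCl·LiCl (THF, −20 °C) gives {5-[2,5-bis(triisopropylsilyloxy)phenyl]furan-3-yl}magnesium chloride F8. Quenching with 2-isopropoxy-4,4,5,5-tetramethyl-1,3,2-dioxaborolane rejoins the route at 8 without palladium.

## Further compounds

F1 | step 7 | 4-methylpent-3-en-1-yl N,N-diisopropylcarbamate | CC(C)=CCCOC(=O)N(C(C)C)C(C)C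
F2 | step 7 | (1R)-1-lithio-4-methylpent-3-en-1-yl N,N-diisopropylcarbamate | CC(C)=CC[C@@H]([Li])OC(=O)N(C(C)C)C(C)C
F3 | step 7 | lithium boronate complex from F2 and 8 | [Li+].CC(C)=CC[C@@H]([B-]1(OC(C)(C)C(C)(C)O1)c1coc(-c2cc(O[Si](C(C)C)(C(C)C)C(C)C)ccc2O[Si](C(C)C)(C(C)C)C(C)C)c1)OC(=O)N(C(C)C)C(C)C
F4 | step 3 | 2,5-bis(triisopropylsilyloxy)-N-methoxy-N-methylbenzamide | CON(C)C(=O)c1cc(O[Si](C(C)C)(C(C)C)C(C)C)ccc1O[Si](C(C)C)(C(C)C)C(C)C
F5 | step 3 | [3-(oxan-2-yloxy)prop-1-yn-1-yl]lithium | [Li]C#CCOC1CCCCO1
F6 | step 3 | 1-[2,5-bis(triisopropylsilyloxy)phenyl]-3-iodo-4-(oxan-2-yloxy)but-2-en-1-one (E/Z mixture) | O=C(C=C(I)COC1CCCCO1)c1cc(O[Si](C(C)C)(C(C)C)C(C)C)ccc1O[Si](C(C)C)(C(C)C)C(C)C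
F7 | step 9 | (1S)-1-{5-[2,5-bis(triisopropylsilyloxy)phenyl]furan-3-yl}-4-methylpent-3-en-1-yl 2-(diethoxyphosphoryl)acetate | CC(C)=CC[C@H](OC(=O)CP(=O)(OCC)OCC)c1coc(-c2cc(O[Si](C(C)C)(C(C)C)C(C)C)ccc2O[Si](C(C)C)(C(C)C)C(C)C)c1
F8 | step 4 | {5-[2,5-bis(triisopropylsilyloxy)phenyl]furan-3-yl}magnesium chloride | Cl[Mg]c1coc(-c2cc(O[Si](C(C)C)(C(C)C)C(C)C)ccc2O[Si](C(C)C)(C(C)C)C(C)C)c1
A1 | alternative 1 | (1S)-1-{5-[2,5-bis(methoxymethoxy)phenyl]-2,5-dihydrofuran-3-yl}-4-methylpent-3-en-1-yl 3-methylbut-2-enoate | CC(C)=CC[C@H](OC(=O)C=C(C)C)C1=CC(c2cc(OCOC)ccc2OCOC)OC1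
A2 | alternative 1 | (3S)-2-({1-[2,5-bis(methoxymethoxy)phenyl]prop-2-en-1-yl}oxymethyl)-6-methylhepta-1,5-dien-3-yl 3-methylbut-2-enoate | CC(C)=CC[C@H](OC(=O)C=C(C)C)C(=C)COC(C=C)c1cc(OCOC)ccc1OCOC
A3 | alternative 2 | (1S)-1-[5-(2-hydroxy-5-methoxyphenyl)furan-3-yl]-4-methylpent-3-en-1-yl 3-methylbut-2-enoate | CC(C)=CC[C@H](OC(=O)C=C(C)C)c1coc(-c2cc(OC)ccc2O)c1
A4 | alternative 2 | (1S)-1-(5-ethynylfuran-3-yl)-4-methylpent-3-en-1-yl 3-methylbut-2-enoate | CC(C)=CC[C@H](OC(=O)C=C(C)C)c1coc(C#C)c1
A5 | alternative 2 | pentacarbonyl(1-methoxyprop-2-en-1-ylidene)chromium | COC(C=C)=[Cr].[C-]#[O+].[C-]#[O+].[C-]#[O+].[C-]#[O+].[C-]#[O+]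
A6 | alternative 3 | (1S)-1-{5-[2,5-bis(tert-butyldimethylsilyloxy)phenyl]furan-3-yl}-4-methylpent-3-en-1-yl 3-methylbut-2-enoate | CC(C)=CC[C@H](OC(=O)C=C(C)C)c1coc(-c2cc(O[Si](C)(C)C(C)(C)C)ccc2O[Si](C)(C)C(C)(C)C)c1
A7 | alternative 3 | 2-{[2,5-bis(tert-butyldimethylsilyloxy)phenyl]ethynyl}-6-methylhepta-2,5-dienal | O=CC(=CCC=C(C)C)C#Cc1cc(O[Si](C)(C)C(C)(C)C)ccc1O[Si](C)(C)C(C)(C)C
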